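## Retrosynthetic overview

1. Target 25 ⇒ enal / enol triflate 23: the C7–C8 bond is closed by a NiCl2/CrCl2 vinyl triflate–aldehyde coupling; ring B (ten-membered) and, by lactonisation in the same flask, the butenolide are formed last.
2. 23 ⇒ iodide 17 + ClCOCH(Me)CO2Me: C9–C8 by acylative Negishi coupling; C14–OAc by Mn(OAc)3 α'-acetoxylation; the enone by Saegusa oxidation of the cycloadduct silyl enol ether.
3. 17 ⇒ ketone 7 + (Z)-allylic bromide 11: C3–C4 by methyl-ketone enolate alkylation; C2–OH by oxazaborolidine-catalysed reduction.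
4. 7 ⇒ silyloxydiene 2 + enedione-aldehyde 5: ring A is made first, by a metal-free catalytic asymmetric Diels–Alder reaction that sets C1 (quaternary) and C10.

Assumption 1: the SMILES is read as (1R,2S,7R,10R,14S,5Z) in briarane numbering (C1 quaternary carbon, C2 isobutyrate carbon, C7 lactone carbinol, C10 ring-fusion CH, C14 acetate carbon); this numbering is used for all intermediates.

Assumption 2: the (S)-oxazaborolidinium ion is written for step 3; its mirror image is used if the sense of induction is found to be opposite.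

## Route

Step 1
Reactants: 1 (E)-pent-3-en-2-one
Product: 2 (E)-2-(triisopropylsilyloxy)penta-1,3-diene
Conditions: iPr3SiOTf, Et3N, Et2O, 0 °C
Reagents that add atoms: triisopropylsilyl triflate, CC(C)[Si](C(C)C)(C(C)C)OS(=O)(=O)C(F)(F)F
Why: Soft enolisation and O-silylation of the methyl ketone on its methyl side (silyl enol ether formation) gives the 2-silyloxydiene with the E alkene untouched.

Step 2
Reactants: 3 2,3-dimethylfuran
Product: 5 (E)-3-methyl-4-oxopent-2-enal, via (Z)-3-methyl-4-oxopent-2-enal 4 (not isolated)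
Conditions: NBS, NaHCO3, acetone/H2O 10:1, −15 °C; then pyridine, 23 °C
Reagents that add atoms: water, O
Why: Oxidative furan ring opening (bromination–hydrolysis) gives the cis-enedione 4, which pyridine isomerises to the more stable trans isomer 5 needed for a trans C9/C2 relationship.

Step 3
Reactants: 2 (E)-2-(triisopropylsilyloxy)penta-1,3-diene; 5 (E)-3-methyl-4-oxopent-2-enal
Product: 6 (1R,2R,6R)-6-acetyl-2,6-dimethyl-4-(triisopropylsilyloxy)cyclohex-3-ene-1-carbaldehyde
Conditions: (S)-o-tolyl-oxazaborolidinium triflimide [from the (S)-α,α-diphenylprolinol-derived oxazaborolidine and Tf2NH] (20 mol%), CH2Cl2, −78 → −40 °C; crude product taken directly into step 4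
Reagents that add atoms: none
Why: Proposed new method: an oxazaborolidinium-catalysed Diels–Alder reaction in which a β,β-disubstituted 4-oxo-2-enal is the dienophile and the quaternary carbon is made at its β-position; the cationic boron binds the less hindered formyl oxygen (with the usual formyl C–H···O contact), which puts the largest LUMO coefficient on C3 of 5, so the unsubstituted CH2 terminus of 2 bonds there ("para" product, bonds C1–C14 and C10–C11), the E geometry is transferred suprafacially (CHO trans to acetyl, i.e. C9 trans to C2) and the catalyst's aryl group shields one enal face so that the diene adds to the C2-Re/C3-Re face to give (1R,10R); the closest known reaction type is the oxazaborolidinium-catalysed Diels–Alder reaction of 2-silyloxydienes with α-substituted or β-monosubstituted enals and with quinones.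

Step 4
Reactants: 6 (1R,2R,6R)-6-acetyl-2,6-dimethyl-4-(triisopropylsilyloxy)cyclohex-3-ene-1-carbaldehyde
Product: 7 C9 alcohol (6 with CHO reduced to CH2OH)
Conditions: NaBH4 (0.35 equiv), MeOH/CH2Cl2, −78 °C
Reagents that add atoms: none
Why: Chemoselective hydride reduction of the aldehyde in the presence of the hindered α-quaternary methyl ketone removes the epimerisable formyl group and leaves the silyl enol ether intact.

Step 5
Reactants: 8 4-methylfuran-2(5H)-one
Product: 9 methyl (Z)-4-bromo-3-methylbut-2-enoate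
Conditions: HBr (gas), MeOH, 0 → 23 °C
Reagents that add atoms: hydrogen bromide, Br; methanol, CO
Why: Acid-mediated lactone opening by bromide at the allylic C–O bond (SN2) followed by Fischer esterification keeps the cis alkene geometry imposed by the ring.

Step 6
Reactants: 9 methyl (Z)-4-bromo-3-methylbut-2-enoate
Product: 10 (Z)-4-bromo-3-methylbut-2-en-1-ol
Conditions: iBu2AlH (2.2 equiv), CH2Cl2, −78 °C
Reagents that add atoms: none
Why: Low-temperature aluminium hydride reduction of the conjugated ester gives the allylic alcohol without touching the allylic bromide or the alkene geometry.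

Step 7
Reactants: 10 (Z)-4-bromo-3-methylbut-2-en-1-ol
Product: 11 (Z)-4-bromo-3-methylbut-2-enyl triethylsilyl ether
Conditions: Et3SiCl, imidazole, CH2Cl2, 0 °C
Reagents that add atoms: chlorotriethylsilane, CC[Si](Cl)(CC)CC
Why: Silylation of the primary alcohol prevents cyclisation to the dihydrofuran and gives a group that survives base but is oxidised directly in step 16.

Step 8
Reactants: 7 C9 alcohol; 11 (Z)-4-bromo-3-methylbut-2-enyl triethylsilyl ether
Product: 13 C3-alkylated hydroxy ketone, via dilithium alkoxide-enolate 12 (not isolated)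
Conditions: LiN(iPr)2 (2.2 equiv), THF, −78 °C; then 11, DMPU, −78 → −40 °C
Reagents that add atoms: none
Why: Kinetic enolate alkylation (SN2) is regiochemically unambiguous because the ketone is enolisable only at its methyl group (C1 is quaternary), and it installs C4–C7 with the Z alkene already in place.

Step 9
Reactants: 13 C3-alkylated hydroxy ketone
Product: 14 C9 iodide
Conditions: PPh3, imidazole, I2 (1.05 equiv, added last), CH2Cl2, 0 °C
Reagents that add atoms: iodine, II
Why: Appel iodination of the only free (primary) hydroxyl is done before the C2 ketone is reduced, so that no 1,4-diol able to close a tetrahydrofuran is ever present.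

Step 10
Reactants: 14 C9 iodide
Product: 15 (2S)-carbinol
Conditions: (R)-2-methyl-CBS-oxazaborolidine (20 mol%), BH3·SMe2, THF, −30 °C; then MeOH
Reagents that add atoms: none
Why: Corey–Bakshi–Shibata reduction sets C2 under catalyst control, the quaternary C1 acting as the large and the C3 methylene as the small substituent, which with the (R)-catalyst gives the 2S alcohol, while the ring ketone stays masked as its silyl enol ether.

Step 11
Reactants: 15 (2S)-carbinol
Product: 16 C2 isobutyrate
Conditions: iPrCOCl, DMAP, pyridine, CH2Cl2, 0 → 40 °C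
Reagents that add atoms: isobutyryl chloride, CC(C)C(Cl)=O
Why: DMAP-catalysed acylation of the hindered secondary alcohol installs the isobutyrate of the target with retention at C2.

Step 12
Reactants: 16 C2 isobutyrate
Product: 17 ring-A enone
Conditions: Pd(OAc)2 (1.2 equiv), MeCN/DMSO, 40 °C
Reagents that add atoms: none
Why: Saegusa–Ito oxidation of the silyl enol ether can only give the C11=C12 enone, because palladium sits on C12 and the only β-hydrogen is on C11, which also erases the C11 stereocentre.

Step 13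
Reactants: 17 ring-A enone
Product: 19 β-keto ester, via alkylzinc iodide 18 (not isolated)
Conditions: Zn dust, LiCl, THF, 35 °C; then ClCOCH(Me)CO2Me, Pd(PPh3)4 (5 mol%), 0 → 23 °C
Reagents that add atoms: methyl 3-chloro-2-methyl-3-oxopropanoate, COC(=O)C(C)C(Cl)=O
Why: Zinc insertion into the primary iodide followed by acylative Negishi coupling forms the C9–C8 bond under non-basic conditions that tolerate the enone and both esters.

Step 14
Reactants: 19 β-keto ester
Product: 21 (Z)-enol triflate, via lithium (Z)-enolate 20 (not isolated)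
Conditions: LiN(SiMe3)2 (1.05 equiv), THF, −78 °C; then N-(5-chloro-2-pyridyl)triflimide, −78 → 0 °C
Reagents that add atoms: N-(5-chloropyridin-2-yl)-1,1,1-trifluoro-N-(trifluoromethylsulfonyl)methanesulfonamide, FC(F)(F)S(=O)(=O)N(c1ccc(Cl)cn1)S(=O)(=O)C(F)(F)F
Why: Only the β-keto ester is deprotonated by one equivalent of base, and O-triflation of its lithium-chelated enolate gives the enol triflate with OTf cis to the ester, as required for lactonisation in step 17.

Step 15
Reactants: 21 (Z)-enol triflate
Product: 22 C14 acetate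
Conditions: Mn(OAc)3·2H2O (3 equiv), benzene, reflux (Dean–Stark)
Reagents that add atoms: manganese triacetate, CC(=O)[O-].CC(=O)[O-].CC(=O)[O-].[Mn+3]
Why: Mn(OAc)3 α'-acetoxylation of the enone goes through the trivalent manganese enolate at C14 (the only α' position) and delivers acetate axially, anti to the axial C1 methyl group of the half-chair whose C2 and C9 side chains are equatorial, which sets 14S (OAc trans to C1-Me, cis to C2).

Step 16
Reactants: 22 C14 acetate
Product: 23 (Z)-enal
Conditions: (COCl)2, DMSO, CH2Cl2, −78 → −30 °C; then iPr2NEt, −78 → 0 °C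
Reagents that add atoms: none
Why: Swern oxidation converts the primary allylic triethylsilyl ether (or any alcohol freed in step 15) directly into the aldehyde, and the low temperature avoids Z/E isomerisation and C14 epimerisation.

Step 17
Reactants: 23 (Z)-enal
Product: 25 target CNP0325467.3, via C7 hydroxy ester 24 (not isolated)
Conditions: CrCl2 (10 equiv), NiCl2 (0.2 equiv), DMSO/THF, 23 °C, slow addition to 2 mM; then aq. NH4Cl
Reagents that add atoms: none
Why: Intramolecular Nozaki–Hiyama–Kishi coupling of the vinyl triflate with the aldehyde closes the ten-membered ring between the two equatorial side chains of ring A, and the chromium alkoxide lactonises onto the cis ester to give the butenolide; C7 is set by the ring-closure geometry (substrate control), which is expected but not assured to favour 7R.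

## Compound list

1 | (E)-pent-3-en-2-one | C/C=C/C(C)=O | starting material
2 | (E)-2-(triisopropylsilyloxy)penta-1,3-diene | C/C=C/C(=C)O[Si](C(C)C)(C(C)C)C(C)C | intermediate
3 | 2,3-dimethylfuran | Cc1occc1C | starting material
4 | (Z)-3-methyl-4-oxopent-2-enal | CC(=O)/C(C)=C\C=O | intermediate
5 | (E)-3-methyl-4-oxopent-2-enal | CC(=O)/C(C)=C/C=O | intermediate
6 | (1R,2R,6R)-6-acetyl-2,6-dimethyl-4-(triisopropylsilyloxy)cyclohex-3-ene-1-carbaldehyde (ring A; C1 bears Me and acetyl, C10 bears CHO trans to acetyl, C11-Me cis to CHO) | C1C(O[Si](C(C)C)(C(C)C)C(C)C)=C[C@@H](C)[C@@H](C=O)[C@]1(C)C(C)=O | intermediate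
7 | C9 alcohol (6 with CHO reduced to CH2OH; stereocentres as in 6) | C1C(O[Si](C(C)C)(C(C)C)C(C)C)=C[C@@H](C)[C@@H](CO)[C@]1(C)C(C)=O | intermediate
8 | 4-methylfuran-2(5H)-one | CC1=CC(=O)OC1 | starting material
9 | methyl (Z)-4-bromo-3-methylbut-2-enoate | COC(=O)/C=C(/C)CBr | intermediate
10 | (Z)-4-bromo-3-methylbut-2-en-1-ol | OC/C=C(/C)CBr | intermediate
11 | (Z)-4-bromo-3-methylbut-2-enyl triethylsilyl ether | CC[Si](CC)(CC)OC/C=C(/C)CBr | intermediate
12 | dilithium alkoxide-enolate of 7 (C9–OLi, C2(OLi)=C3H2) | C1C(O[Si](C(C)C)(C(C)C)C(C)C)=C[C@@H](C)[C@@H](CO[Li])[C@]1(C)C(=C)O[Li] | intermediate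
13 | C3-alkylated hydroxy ketone (C2 ketone carrying CH2CH2C(Me)=CHCH2OSiEt3, 5Z; C9–OH) | C1C(O[Si](C(C)C)(C(C)C)C(C)C)=C[C@@H](C)[C@@H](CO)[C@]1(C)C(=O)CC/C(C)=C\CO[Si](CC)(CC)CC | intermediate
14 | C9 iodide (13 with CH2OH replaced by CH2I) | C1C(O[Si](C(C)C)(C(C)C)C(C)C)=C[C@@H](C)[C@@H](CI)[C@]1(C)C(=O)CC/C(C)=C\CO[Si](CC)(CC)CC | intermediate
15 | (2S)-carbinol (14 with the C2 ketone reduced) | C1C(O[Si](C(C)C)(C(C)C)C(C)C)=C[C@@H](C)[C@@H](CI)[C@]1(C)[C@@H](O)CC/C(C)=C\CO[Si](CC)(CC)CC | intermediate
16 | C2 isobutyrate of 15 | C1C(O[Si](C(C)C)(C(C)C)C(C)C)=C[C@@H](C)[C@@H](CI)[C@]1(C)[C@@H](OC(=O)C(C)C)CC/C(C)=C\CO[Si](CC)(CC)CC | intermediate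
17 | ring-A enone (C13 ketone, C11=C12, C11-Me; C9 iodide; C2 isobutyrate) | C1C(=O)C=C(C)[C@@H](CI)[C@]1(C)[C@@H](OC(=O)C(C)C)CC/C(C)=C\CO[Si](CC)(CC)CC | intermediate
18 | alkylzinc iodide (17 with C9–ZnI) | C1C(=O)C=C(C)[C@@H](C[Zn]I)[C@]1(C)[C@@H](OC(=O)C(C)C)CC/C(C)=C\CO[Si](CC)(CC)CC | intermediate
19 | β-keto ester (C9H2–C8(=O)–C17H(Me)–CO2Me; C17 epimers) | C1C(=O)C=C(C)[C@@H](CC(=O)C(C)C(=O)OC)[C@]1(C)[C@@H](OC(=O)C(C)C)CC/C(C)=C\CO[Si](CC)(CC)CC | intermediate
20 | lithium (Z)-enolate of 19 | C1C(=O)C=C(C)[C@@H](C/C(O[Li])=C(\C)C(=O)OC)[C@]1(C)[C@@H](OC(=O)C(C)C)CC/C(C)=C\CO[Si](CC)(CC)CC | intermediate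
21 | (Z)-enol triflate (C8–OTf cis to CO2Me) | C1C(=O)C=C(C)[C@@H](C/C(OS(=O)(=O)C(F)(F)F)=C(\C)C(=O)OC)[C@]1(C)[C@@H](OC(=O)C(C)C)CC/C(C)=C\CO[Si](CC)(CC)CC | intermediate
22 | C14 acetate (14S; OAc trans to C1-Me) | CC(=O)O[C@@H]1C(=O)C=C(C)[C@@H](C/C(OS(=O)(=O)C(F)(F)F)=C(\C)C(=O)OC)[C@]1(C)[C@@H](OC(=O)C(C)C)CC/C(C)=C\CO[Si](CC)(CC)CC | intermediate
23 | (Z)-enal (22 with CH2OSiEt3 oxidised to CHO at C7) | CC(=O)O[C@@H]1C(=O)C=C(C)[C@@H](C/C(OS(=O)(=O)C(F)(F)F)=C(\C)C(=O)OC)[C@]1(C)[C@@H](OC(=O)C(C)C)CC/C(C)=C\C=O | intermediate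
24 | C7 hydroxy ester (ring B closed; C7–OH cis to CO2Me across C8=C17) | CC(=O)O[C@@H]1C(=O)C=C(C)[C@H]2C/C(=C(\C)C(=O)OC)[C@H](O)/C=C(/C)CC[C@H](OC(=O)C(C)C)[C@@]21C | intermediate
25 | CNP0325467.3, (1R,2S,5Z,7R,10R,14S)-briarane butenolide with 14-acetate and 2-isobutyrate | CC(=O)O[C@@H]1C(=O)C=C(C)[C@H]2CC3=C(C)C(=O)O[C@@H]3/C=C(/C)CC[C@H](OC(=O)C(C)C)[C@@]21C | target

## Step count and risks

Total step count: 17. Longest linear sequence: 13 steps (step 1 or 2, then 3, 4, 8–17; the branch 5–7–8–17 is also 13).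

Three steps most likely to fail:

Step 3 (the proposed new Diels–Alder reaction). The risks are rate at the β,β-disubstituted carbon, ketone-versus-aldehyde regiocontrol and enantioselectivity. The fallback sets out from 2 and 5 and gives up catalytic enantiocontrol in the cycloaddition: the reaction is run with Me2AlCl in CH2Cl2 at −78 °C (or thermally in toluene), the established behaviour of 2-silyloxydienes towards 4-oxo-enals, to give 6 as a racemate, i.e. together with ent-6 F1. Steps 4, 8 and 9 on the racemate then also give ent-7 F2, the dilithium alkoxide-enolate of ent-7 F3, ent-13 F4 and ent-14 F5. In step 10 the (R)-oxazaborolidine reduces both iodo ketones with the same sense at C2, giving 15 and the ring-enantiomeric (2S)-carbinol F6, which are diastereomers and are separated by chromatography. The fallback comes back to the route at 15, with at most half the material and with absolute configuration resting on the oxazaborolidine-catalysed reduction.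

Step 17 (ten-membered ring closure and C7 configuration). The fallback changes the ring-closing reaction to a ketone–aldehyde pinacol coupling and sets out from 19. PPTS in MeOH removes the silyl group to give allylic alcohol F7, and MnO2 gives keto ester enal F8. SmI2 (2.2 equiv, THF, −78 °C) closes ring B by chelation-controlled pinacol coupling of the β-keto ester carbonyl with the aldehyde, and the C7 alkoxide lactonises onto the ester to give β-hydroxy-γ-lactone F9. Mn(OAc)3·2H2O in refluxing benzene then gives the C14 acetate F10, and Burgess reagent dehydrates the tertiary alcohol into conjugation, coming back at 25. If only the C7 configuration is wrong after step 17, the γ-centre can instead be equilibrated through the 2-silyloxyfuran.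

Step 15 (chemo- and stereoselectivity of the direct acetoxylation). The fallback replaces the manganese enolate by a two-stage Rubottom-type acetoxylation and sets out from 21. tBuMe2SiOTf and Et3N in CH2Cl2 at −78 °C give the cross-conjugated 2-silyloxydiene F11 without strong base, which the enol triflate would not tolerate. Pb(OAc)4 in CH2Cl2 at −40 °C acetoxylates C14 of the electron-rich diene anti to the C1 methyl group, coming back at 22.

## Further compounds

F1 | step 3 | ent-6, (1S,2S,6S)-6-acetyl-2,6-dimethyl-4-(triisopropylsilyloxy)cyclohex-3-ene-1-carbaldehyde | C1C(O[Si](C(C)C)(C(C)C)C(C)C)=C[C@H](C)[C@H](C=O)[C@@]1(C)C(C)=O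
F2 | step 3 | ent-7, enantiomer of the C9 alcohol | C1C(O[Si](C(C)C)(C(C)C)C(C)C)=C[C@H](C)[C@H](CO)[C@@]1(C)C(C)=O
F3 | step 3 | dilithium alkoxide-enolate of ent-7 | C1C(O[Si](C(C)C)(C(C)C)C(C)C)=C[C@H](C)[C@H](CO[Li])[C@@]1(C)C(=C)O[Li]
F4 | step 3 | ent-13, enantiomer of the C3-alkylated hydroxy ketone | C1C(O[Si](C(C)C)(C(C)C)C(C)C)=C[C@H](C)[C@H](CO)[C@@]1(C)C(=O)CC/C(C)=C\CO[Si](CC)(CC)CC
F5 | step 3 | ent-14, enantiomer of the C9 iodide | C1C(O[Si](C(C)C)(C(C)C)C(C)C)=C[C@H](C)[C@H](CI)[C@@]1(C)C(=O)CC/C(C)=C\CO[Si](CC)(CC)CC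
F6 | step 3 | (2S)-carbinol of the enantiomeric ring (diastereomer of 15) | C1C(O[Si](C(C)C)(C(C)C)C(C)C)=C[C@H](C)[C@H](CI)[C@@]1(C)[C@@H](O)CC/C(C)=C\CO[Si](CC)(CC)CC
F7 | step 17 | allylic alcohol (19 without the triethylsilyl group) | C1C(=O)C=C(C)[C@@H](CC(=O)C(C)C(=O)OC)[C@]1(C)[C@@H](OC(=O)C(C)C)CC/C(C)=C\CO
F8 | step 17 | keto ester (Z)-enal | C1C(=O)C=C(C)[C@@H](CC(=O)C(C)C(=O)OC)[C@]1(C)[C@@H](OC(=O)C(C)C)CC/C(C)=C\C=O
F9 | step 17 | β-hydroxy-γ-lactone with ring B closed (C8–OH, C17–H; C8 and C17 unassigned) | C1C(=O)C=C(C)[C@H]2CC3(O)C(C)C(=O)O[C@@H]3/C=C(/C)CC[C@H](OC(=O)C(C)C)[C@@]21C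
F10 | step 17 | C14 acetate of F9 | CC(=O)O[C@@H]1C(=O)C=C(C)[C@H]2CC3(O)C(C)C(=O)O[C@@H]3/C=C(/C)CC[C@H](OC(=O)C(C)C)[C@@]21C
F11 | step 15 | cross-conjugated 2-(tert-butyldimethylsilyloxy)diene of 21 (C13–OSi, C13=C14, C11=C12) | C1=C(O[Si](C)(C)C(C)(C)C)C=C(C)[C@@H](C/C(OS(=O)(=O)C(F)(F)F)=C(\C)C(=O)OC)[C@]1(C)[C@@H](OC(=O)C(C)C)CC/C(C)=C\CO[Si](CC)(CC)CC
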